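Ring B, the 3,5-dihydroxyphenyl group on C3 of the dihydrobenzofuran, is a resorcinol joined through its C1' to C3 and oxygenated at C3' and C5': the oxygen pattern of a folded triketide. It is therefore not attached as an arene but grown last. A hexane-1,3,5-trione bound to C3 through its C1 carbonyl is closed by base, the methyl carbon C6 bonding to C1; loss of water and enolisation then give the aromatic ring, with both hydroxyls in place, in one operation. The precursor is the benzyl-protected trans-(2S,3S)-3-acyl-2-aryl-dihydrobenzofuran, reached from a chromone by asymmetric arylation and oxidative ring contraction.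

Key step: step 9

Remark (numbering): benzofuran numbering O1, C2, C3, C3a, C4–C7, C7a is used; ring A is the benzo ring and ring B the resorcinol. The target is the trans-(2S,3S) isomer.

Remark (assumption): the PyOX–palladium catalyst is taken to select the chromone face as it does that of other cyclic enones, so the (R)-ligand, (4R)-4-tert-butyl-2-(pyridin-2-yl)-4,5-dihydro-1,3-oxazole, is expected to give the (2S)-flavanone. The sense would be confirmed on the flavanone before going on.

Remark (protecting groups): all phenols are carried as benzyl ethers so that the last step is a neutral hydrogenolysis. The C2–O bond of a 2-(4-alkoxyphenyl)dihydrobenzofuran is a benzylic ether that a Lewis acid strong enough to cleave aryl methyl ethers could ionise.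

Step 1
Reactants: 1 5,7-dihydroxy-4H-chromen-4-one
Product: 2 5-hydroxy-4-oxo-4H-chromen-7-yl trifluoromethanesulfonate
Conditions: PhNTf2 (1.05 equiv), K2CO3 (1.1 equiv), DMF, 0 → 20 °C
Reagents that add atoms: N-phenylbis(trifluoromethanesulfonimide), O=S(=O)(N(c1ccccc1)S(=O)(=O)C(F)(F)F)C(F)(F)F
Why: Chemoselective O-triflation of a phenol: the 7-OH is the more acidic, unhindered hydroxyl while the 5-OH is held in a hydrogen bond to the C4 carbonyl, so one equivalent of the mild triflyl donor should sulfonylate O7 only.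

Step 2
Reactants: 3 1-(benzyloxy)-4-ethenylbenzene (4-benzyloxystyrene); 2 5-hydroxy-4-oxo-4H-chromen-7-yl trifluoromethanesulfonate
Product: 5 7-{2-[4-(benzyloxy)phenyl]ethyl}-5-hydroxy-4H-chromen-4-one, via B-alkyl-9-BBN borane 4 (not isolated)
Conditions: 3 (slight excess over borane), 9-BBN (0.5 M in THF), 0 → 20 °C; then 2, PdCl2(dppf) (5 mol %), K3PO4 (3 M aq.), DMF, 50 °C
Reagents that add atoms: none
Why: Anti-Markovnikov hydroboration of the styrene with 9-BBN followed by B-alkyl Suzuki–Miyaura coupling with the aryl triflate joins C7 to the saturated two-carbon chain in one flask, the chelated 5-OH and the pyranone ring tolerating phosphate base at 50 °C.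

Step 3
Reactants: 5 7-{2-[4-(benzyloxy)phenyl]ethyl}-5-hydroxy-4H-chromen-4-one
Product: 6 5-(benzyloxy)-7-{2-[4-(benzyloxy)phenyl]ethyl}-4H-chromen-4-one
Conditions: BnBr (1.3 equiv), K2CO3, DMF, 60 °C
Reagents that add atoms: benzyl bromide, BrCc1ccccc1
Why: Williamson etherification: carbonate in warm DMF frees the hydrogen-bonded 5-OH as its phenoxide, which benzyl bromide alkylates, and the chromone is inert to K2CO3.

Step 4
Reactants: 6 5-(benzyloxy)-7-{2-[4-(benzyloxy)phenyl]ethyl}-4H-chromen-4-one; 7 [4-(benzyloxy)phenyl]boronic acid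
Product: 8 (2S)-5-(benzyloxy)-2-[4-(benzyloxy)phenyl]-7-{2-[4-(benzyloxy)phenyl]ethyl}-2,3-dihydro-4H-chromen-4-one
Conditions: Pd(OCOCF3)2 (5 mol %), (R)-t-BuPyOX (6 mol %), NH4PF6 (30 mol %), H2O (5 equiv), ClCH2CH2Cl, 40–60 °C
Reagents that add atoms: none
Why: Asymmetric conjugate addition of an arylboronic acid to a chromone with a cationic divalent palladium–PyOX catalyst (transmetalation, insertion of C2=C3 into the aryl–palladium bond, protonolysis of the palladium enolate): the tert-butyl group of the ligand shields one face of the bound enone so that the aryl group reaches C2 from the other face and sets the (2S) centre, the (R)-ligand being chosen because the (S)-ligand directs aryl groups to the opposite face of cyclic enones.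

Step 5
Reactants: 8 (2S)-5-(benzyloxy)-2-[4-(benzyloxy)phenyl]-7-{2-[4-(benzyloxy)phenyl]ethyl}-2,3-dihydro-4H-chromen-4-one
Product: 10 methyl (2S,3S)-4-(benzyloxy)-2-[4-(benzyloxy)phenyl]-6-{2-[4-(benzyloxy)phenyl]ethyl}-2,3-dihydro-1-benzofuran-3-carboxylate, via 4-methoxy-2H-chromene enol ether 9 (not isolated)
Conditions: PhI(OAc)2 (1.2 equiv), HC(OMe)3, conc. H2SO4 (cat.), 0 → 20 °C; aqueous work-up
Reagents that add atoms: trimethyl orthoformate, COC(OC)OC
Why: Oxidative ring contraction of a flavanone with a trivalent iodine reagent (1,2-aryl shift): acid and orthoformate give enol ether 9, PhI(OAc)2 bonds to C3 on the face anti to the C2 aryl group, methanol adds to C4, and ring A carbon C4a then shifts from C4 to C3 anti to the leaving iodobenzene, so that C4 ends as the ester carbon and the new C3 centre stands trans to the untouched C2 centre, which is also the more stable arrangement.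

Step 6
Reactants: 10 methyl (2S,3S)-4-(benzyloxy)-2-[4-(benzyloxy)phenyl]-6-{2-[4-(benzyloxy)phenyl]ethyl}-2,3-dihydro-1-benzofuran-3-carboxylate
Product: 11 (2S,3S)-4-(benzyloxy)-2-[4-(benzyloxy)phenyl]-6-{2-[4-(benzyloxy)phenyl]ethyl}-2,3-dihydro-1-benzofuran-3-carboxylic acid
Conditions: LiOH·H2O (3 equiv), THF/H2O, 0 → 20 °C; then aq. HCl to pH 3
Reagents that add atoms: lithium hydroxide, [Li+].[OH-]
Why: Ester saponification (BAc2) with LiOH near 0 °C, where hydroxide attack at the ester carbonyl should outrun deprotonation at C3, the existing trans relationship being also the thermodynamic one and C2 not being involved.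

Step 7
Reactants: 12 pentane-2,4-dione (acetylacetone)
Product: 13 2,4-bis(trimethylsilyloxy)penta-1,3-diene
Conditions: Me3SiOTf (2.2 equiv), Et3N (2.4 equiv), Et2O, 0 → 20 °C; distillation
Reagents that add atoms: trimethylsilyl trifluoromethanesulfonate, C[Si](C)(C)OS(=O)(=O)C(F)(F)F
Why: Twofold enol silylation of a 1,3-diketone under soft enolisation (Me3SiOTf/Et3N) should give the bis(silyl enol ether), a neutral equivalent of the acetylacetone dianion that is nucleophilic at its terminal CH2.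

Step 8
Reactants: 11 (2S,3S)-4-(benzyloxy)-2-[4-(benzyloxy)phenyl]-6-{2-[4-(benzyloxy)phenyl]ethyl}-2,3-dihydro-1-benzofuran-3-carboxylic acid; 13 2,4-bis(trimethylsilyloxy)penta-1,3-diene
Product: 15 1-[(2S,3S)-4-(benzyloxy)-2-[4-(benzyloxy)phenyl]-6-{2-[4-(benzyloxy)phenyl]ethyl}-2,3-dihydro-1-benzofuran-3-yl]hexane-1,3,5-trione, via acid chloride 14 (not isolated)
Conditions: (COCl)2, DMF (cat.), CH2Cl2, 0 → 20 °C, evaporate; then 13, CH2Cl2, −78 → 20 °C; aq. NH4Cl
Reagents that add atoms: none
Why: Acid chloride formation (oxalyl chloride, DMF catalysis) followed by Mukaiyama-type C-acylation of the bis(silyl enol ether) at its terminal carbon builds the 1,3,5-triketone without any base, so the C3–H next to the new ketone and the ring C2–O bond are not endangered and both stereocentres are kept.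

Step 9
Reactants: 15 1-[(2S,3S)-4-(benzyloxy)-2-[4-(benzyloxy)phenyl]-6-{2-[4-(benzyloxy)phenyl]ethyl}-2,3-dihydro-1-benzofuran-3-yl]hexane-1,3,5-trione
Product: 17 5-[(2S,3S)-4-(benzyloxy)-2-[4-(benzyloxy)phenyl]-6-{2-[4-(benzyloxy)phenyl]ethyl}-2,3-dihydro-1-benzofuran-3-yl]benzene-1,3-diol, via aldol adduct 16 (not isolated)
Conditions: KOH (2 M aq.), 1,4-dioxane, argon, 20 → 50 °C; then aq. HCl to pH 3
Reagents that add atoms: none
Why: Hydroxide converts 15 into its bis-enolate at the two inner CH2 groups, and the small equilibrium share of enolate at the terminal methyl carbon C6 adds to the C1 carbonyl (the carbon bonded to C3) to give aldol 16, which loses water by E1cB and tautomerises, the oxygens of the C3 and C5 carbonyls becoming the two hydroxyls of ring B. The closest known reaction type is the alkali-induced aldol aromatisation of heptane-2,4,6-trione to orcinol, the laboratory counterpart of polyketide folding. Ring B closes in the 6-(enolendo)-exo-trig mode, since the enolate C5=C6 bond lies inside the new ring and the C1 carbonyl oxygen outside it. No stereocentre is formed (the carbinol carbon of 16 carries two equivalent ring arms) and C2 and C3 are only carried through, the fixed C2 centre returning C3 to trans should it enolise. The step needs C–C closure from the methyl end to beat O-cyclisation, retro-Claisen cleavage and enolisation towards C3 (which would expel O1 by β-elimination or give a spiro aldol that cannot aromatise). Aqueous alkali secures this because a 4-pyranone is reopened to the triketone under these conditions, the enolised carbonyls resist hydroxide, the C3–H is flanked by the C2 aryl and C4 benzyloxy groups and its enolate would suffer allylic strain with the latter, and only the methyl-end aldol drains irreversibly into an arene.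

Step 10
Reactants: 17 5-[(2S,3S)-4-(benzyloxy)-2-[4-(benzyloxy)phenyl]-6-{2-[4-(benzyloxy)phenyl]ethyl}-2,3-dihydro-1-benzofuran-3-yl]benzene-1,3-diol
Product: 18 5-[(2S,3S)-4-hydroxy-2-(4-hydroxyphenyl)-6-[2-(4-hydroxyphenyl)ethyl]-2,3-dihydro-1-benzofuran-3-yl]benzene-1,3-diol
Conditions: H2 (1 atm), 10% Pd/C, EtOAc/MeOH, 20 °C
Reagents that add atoms: none
Why: Catalytic hydrogenolysis of the three benzyl aryl ethers over Pd/C frees the phenols under neutral conditions, the more hindered secondary C2–O bond of the dihydrobenzofuran and both stereocentres remaining untouched at 1 atm and 20 °C.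

Compound list
1 | 5,7-dihydroxy-4H-chromen-4-one | O=c1ccoc2cc(O)cc(O)c12 | starting material
2 | 5-hydroxy-4-oxo-4H-chromen-7-yl trifluoromethanesulfonate | O=c1ccoc2cc(OS(=O)(=O)C(F)(F)F)cc(O)c12 | intermediate
3 | 1-(benzyloxy)-4-ethenylbenzene (4-benzyloxystyrene) | C=Cc1ccc(OCc2ccccc2)cc1 | starting material
4 | 9-{2-[4-(benzyloxy)phenyl]ethyl}-9-borabicyclo[3.3.1]nonane | C1CCC2CCCC1B2CCc1ccc(OCc2ccccc2)cc1 | intermediate
5 | 7-{2-[4-(benzyloxy)phenyl]ethyl}-5-hydroxy-4H-chromen-4-one | O=c1ccoc2cc(CCc3ccc(OCc4ccccc4)cc3)cc(O)c12 | intermediate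
6 | 5-(benzyloxy)-7-{2-[4-(benzyloxy)phenyl]ethyl}-4H-chromen-4-one | O=c1ccoc2cc(CCc3ccc(OCc4ccccc4)cc3)cc(OCc3ccccc3)c12 | intermediate
7 | [4-(benzyloxy)phenyl]boronic acid | OB(O)c1ccc(OCc2ccccc2)cc1 | starting material
8 | (2S)-5-(benzyloxy)-2-[4-(benzyloxy)phenyl]-7-{2-[4-(benzyloxy)phenyl]ethyl}-2,3-dihydro-4H-chromen-4-one | O=C1C[C@@H](c2ccc(OCc3ccccc3)cc2)Oc2cc(CCc3ccc(OCc4ccccc4)cc3)cc(OCc3ccccc3)c12 | intermediate
9 | (2S)-5-(benzyloxy)-2-[4-(benzyloxy)phenyl]-7-{2-[4-(benzyloxy)phenyl]ethyl}-4-methoxy-2H-chromene | COC1=C[C@@H](c2ccc(OCc3ccccc3)cc2)Oc2cc(CCc3ccc(OCc4ccccc4)cc3)cc(OCc3ccccc3)c12 | intermediate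
10 | methyl (2S,3S)-4-(benzyloxy)-2-[4-(benzyloxy)phenyl]-6-{2-[4-(benzyloxy)phenyl]ethyl}-2,3-dihydro-1-benzofuran-3-carboxylate (trans) | c1ccccc1COc1ccc(CCc2cc(OCc4ccccc4)c3c(c2)O[C@H](c2ccc(OCc4ccccc4)cc2)[C@H]3C(=O)OC)cc1 | intermediate
11 | (2S,3S)-4-(benzyloxy)-2-[4-(benzyloxy)phenyl]-6-{2-[4-(benzyloxy)phenyl]ethyl}-2,3-dihydro-1-benzofuran-3-carboxylic acid | c1ccccc1COc1ccc(CCc2cc(OCc4ccccc4)c3c(c2)O[C@H](c2ccc(OCc4ccccc4)cc2)[C@H]3C(=O)O)cc1 | intermediate
12 | pentane-2,4-dione (acetylacetone) | CC(=O)CC(C)=O | starting material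
13 | 2,4-bis(trimethylsilyloxy)penta-1,3-diene | C=C(O[Si](C)(C)C)C=C(C)O[Si](C)(C)C | intermediate
14 | (2S,3S)-4-(benzyloxy)-2-[4-(benzyloxy)phenyl]-6-{2-[4-(benzyloxy)phenyl]ethyl}-2,3-dihydro-1-benzofuran-3-carbonyl chloride | c1ccccc1COc1ccc(CCc2cc(OCc4ccccc4)c3c(c2)O[C@H](c2ccc(OCc4ccccc4)cc2)[C@H]3C(=O)Cl)cc1 | intermediate
15 | 1-[(2S,3S)-4-(benzyloxy)-2-[4-(benzyloxy)phenyl]-6-{2-[4-(benzyloxy)phenyl]ethyl}-2,3-dihydro-1-benzofuran-3-yl]hexane-1,3,5-trione | c1ccccc1COc1ccc(CCc2cc(OCc4ccccc4)c3c(c2)O[C@H](c2ccc(OCc4ccccc4)cc2)[C@H]3C(=O)CC(=O)CC(C)=O)cc1 | intermediate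
16 | 5-[(2S,3S)-4-(benzyloxy)-2-[4-(benzyloxy)phenyl]-6-{2-[4-(benzyloxy)phenyl]ethyl}-2,3-dihydro-1-benzofuran-3-yl]-5-hydroxycyclohexane-1,3-dione | c1ccccc1COc1ccc(CCc2cc(OCc4ccccc4)c3c(c2)O[C@H](c2ccc(OCc4ccccc4)cc2)[C@H]3C4(O)CC(=O)CC(=O)C4)cc1 | intermediate
17 | 5-[(2S,3S)-4-(benzyloxy)-2-[4-(benzyloxy)phenyl]-6-{2-[4-(benzyloxy)phenyl]ethyl}-2,3-dihydro-1-benzofuran-3-yl]benzene-1,3-diol | c1ccccc1COc1ccc(CCc2cc(OCc4ccccc4)c3c(c2)O[C@H](c2ccc(OCc4ccccc4)cc2)[C@H]3c2cc(O)cc(O)c2)cc1 | intermediate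
18 | 5-[(2S,3S)-4-hydroxy-2-(4-hydroxyphenyl)-6-[2-(4-hydroxyphenyl)ethyl]-2,3-dihydro-1-benzofuran-3-yl]benzene-1,3-diol | Oc1ccc(CCc2cc(O)c3c(c2)O[C@H](c2ccc(O)cc2)[C@H]3c2cc(O)cc(O)c2)cc1 | target

Total step count: 10. Longest linear sequence: 9 steps (steps 1–6 and 8–10); step 7 is a one-step side branch.

Steps most likely to fail

Step 9. Retro-Claisen cleavage of the triketone by hydroxide, or deprotonation at C3 followed by β-elimination of O1, may outpace the slow attack of the methyl-end enolate on the hindered C1 carbonyl. The fallback sets out from acid 11 (through acid chloride 14) and returns at 17. It keeps the ring construction but makes the nucleophile acidic enough to close ring B near neutrality. Acid chloride 14 would be condensed, under the base-free conditions of step 8, with 1-methoxy-1,3,5-tris(trimethylsilyloxy)hexa-1,3,5-triene F1, the tris(silyl enol ether) obtained beforehand from commercial methyl 3,5-dioxohexanoate by exhaustive O-silylation. Mild aqueous work-up should give the 3,5,7-trioxoheptanoate, methyl 7-(dihydrobenzofuran-3-yl)-3,5,7-trioxoheptanoate F2. Its C2 methylene, flanked by ketone and ester, should add to the C7 ketone in pH 9 buffer or with K2CO3 in MeOH at 20 °C, and dehydration then gives the β-resorcylate, methyl 2,4-dihydroxy-6-(dihydrobenzofuran-3-yl)benzoate F3. Heating with aqueous KOH in dioxane would hydrolyse the hindered ester to the β-resorcylic acid, 2,4-dihydroxy-6-(dihydrobenzofuran-3-yl)benzoic acid F4, which loses CO2 under the same conditions to give 17. By then C3 carries an arene and is no longer acidic.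

Step 5. Slow enol ether formation at the hindered, electron-rich C4 ketone may let dehydrogenation to the flavone or migration of the C2 aryl group compete with the shift of ring A, and the acid may ionise the C2–O bond and erode the C2 centre. The fallback sets out from 8 and returns at acid 11, replacing steps 5 and 6. It moves the ring contraction from the ketone to the alkene. NaBH4 in MeOH/THF at 0 °C would reduce 8 to the cis-(2S,4S)-flavan-4-ol F5, whose C4 configuration is lost in the next stage. Neutral dehydration with methyl N-(triethylammoniosulfonyl)carbamate in toluene at 50 °C should give the (2S)-2-aryl-2H-chromene F6. Tl(NO3)3·3H2O in MeOH/HC(OMe)3 at −20 °C would then add trivalent thallium to C3 anti to the aryl group and methanol to C4, and the shift of ring A from C4 to C3 (a known ring contraction of 2H-chromenes) gives the trans-(2S,3S) 3-(dimethoxymethyl)dihydrobenzofuran F7. Aqueous HCl in THF would free the aldehyde, the trans-(2S,3S) dihydrobenzofuran-3-carbaldehyde F8, and Pinnick oxidation (NaClO2, NaH2PO4, 2-methylbut-2-ene, t-BuOH/H2O) gives 11.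

Step 4. Facial selectivity may be low with the electron-rich boronic acid, or the boronic acid may be lost by protodeboronation and homocoupling before the hindered, deactivated enone reacts. The fallback sets out from 6 and returns at 8. It obtains the enantiomer by kinetic resolution instead of asymmetric induction. Chromone 6 and boronic acid 7 would be joined with the achiral, more forgiving catalyst Pd(OCOCF3)2/2,2'-bipyridine in AcOH/THF/H2O at 60 °C to give the racemic flavanone F9. Asymmetric transfer hydrogenation with RuCl[(R,R)-TsDPEN](p-cymene) and HCO2H/Et3N is a known kinetic resolution of flavanones. The catalyst antipode is chosen so that the (2R)-ketone is the one reduced, to the cis-(2R,4R)-flavan-4-ol F10, and unreacted (2S)-8 is separated by chromatography. Scalemic material from step 4 could be upgraded in the same way.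

Further compounds
F1 | step 9 | 1-methoxy-1,3,5-tris(trimethylsilyloxy)hexa-1,3,5-triene | COC(O[Si](C)(C)C)=CC(O[Si](C)(C)C)=CC(=C)O[Si](C)(C)C
F2 | step 9 | methyl 7-[(2S,3S)-4-(benzyloxy)-2-[4-(benzyloxy)phenyl]-6-{2-[4-(benzyloxy)phenyl]ethyl}-2,3-dihydro-1-benzofuran-3-yl]-3,5,7-trioxoheptanoate | c1ccccc1COc1ccc(CCc2cc(OCc4ccccc4)c3c(c2)O[C@H](c2ccc(OCc4ccccc4)cc2)[C@H]3C(=O)CC(=O)CC(=O)CC(=O)OC)cc1
F3 | step 9 | methyl 2,4-dihydroxy-6-[(2S,3S)-4-(benzyloxy)-2-[4-(benzyloxy)phenyl]-6-{2-[4-(benzyloxy)phenyl]ethyl}-2,3-dihydro-1-benzofuran-3-yl]benzoate | c1ccccc1COc1ccc(CCc2cc(OCc4ccccc4)c3c(c2)O[C@H](c2ccc(OCc4ccccc4)cc2)[C@H]3c2cc(O)cc(O)c2C(=O)OC)cc1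
F4 | step 9 | 2,4-dihydroxy-6-[(2S,3S)-4-(benzyloxy)-2-[4-(benzyloxy)phenyl]-6-{2-[4-(benzyloxy)phenyl]ethyl}-2,3-dihydro-1-benzofuran-3-yl]benzoic acid | c1ccccc1COc1ccc(CCc2cc(OCc4ccccc4)c3c(c2)O[C@H](c2ccc(OCc4ccccc4)cc2)[C@H]3c2cc(O)cc(O)c2C(=O)O)cc1
F5 | step 5 | (2S,4S)-5-(benzyloxy)-2-[4-(benzyloxy)phenyl]-7-{2-[4-(benzyloxy)phenyl]ethyl}-3,4-dihydro-2H-chromen-4-ol | O[C@H]1C[C@@H](c2ccc(OCc3ccccc3)cc2)Oc2cc(CCc3ccc(OCc4ccccc4)cc3)cc(OCc3ccccc3)c12
F6 | step 5 | (2S)-5-(benzyloxy)-2-[4-(benzyloxy)phenyl]-7-{2-[4-(benzyloxy)phenyl]ethyl}-2H-chromene | C1=C[C@@H](c2ccc(OCc3ccccc3)cc2)Oc2cc(CCc3ccc(OCc4ccccc4)cc3)cc(OCc3ccccc3)c12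
F7 | step 5 | (2S,3S)-4-(benzyloxy)-2-[4-(benzyloxy)phenyl]-6-{2-[4-(benzyloxy)phenyl]ethyl}-3-(dimethoxymethyl)-2,3-dihydro-1-benzofuran | c1ccccc1COc1ccc(CCc2cc(OCc4ccccc4)c3c(c2)O[C@H](c2ccc(OCc4ccccc4)cc2)[C@H]3C(OC)OC)cc1
F8 | step 5 | (2S,3S)-4-(benzyloxy)-2-[4-(benzyloxy)phenyl]-6-{2-[4-(benzyloxy)phenyl]ethyl}-2,3-dihydro-1-benzofuran-3-carbaldehyde | c1ccccc1COc1ccc(CCc2cc(OCc4ccccc4)c3c(c2)O[C@H](c2ccc(OCc4ccccc4)cc2)[C@H]3C=O)cc1
F9 | step 4 | racemic 5-(benzyloxy)-2-[4-(benzyloxy)phenyl]-7-{2-[4-(benzyloxy)phenyl]ethyl}-2,3-dihydro-4H-chromen-4-one | O=C1CC(c2ccc(OCc3ccccc3)cc2)Oc2cc(CCc3ccc(OCc4ccccc4)cc3)cc(OCc3ccccc3)c12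
F10 | step 4 | (2R,4R)-5-(benzyloxy)-2-[4-(benzyloxy)phenyl]-7-{2-[4-(benzyloxy)phenyl]ethyl}-3,4-dihydro-2H-chromen-4-ol | O[C@@H]1C[C@H](c2ccc(OCc3ccccc3)cc2)Oc2cc(CCc3ccc(OCc4ccccc4)cc3)cc(OCc3ccccc3)c12
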